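## Structural features

The target is the 3-hydroxy-4-methoxybenzoate (isovanillate) of a cis-fused bicyclo[5.3.0]dec-2-ene diol of the daucane type. Cyclopentane ring A (C6–C7–C8–C9–C10) and cycloheptene ring B (C1–C2–C3–C4–C5–C6–C10) share the C6–C10 bond. Numbering used throughout: C1 is the CH carrying the aroyloxy group, C2=C3 the trisubstituted alkene with its methyl on C3, C4 and C5 the CH2 pair of ring B, C6 the quaternary methyl carbon, C7 and C8 the CH2 pair of ring A, C9 the tertiary carbinol bearing isopropyl, C10 the ring-fusion CH. The four stereocentres are contiguous (C1, C6 and C9 are all bonded to C10). With β defined as the face of H-10, the C6 methyl, the C9 isopropyl and H-1 are β, and the C9 hydroxyl and the C1 aroyloxy group are α; this is (1R,6R,9R,10S). Fragile points are the allylic benzoate (ionisation, elimination, acyl loss under base), the free phenol, and, whenever C1 is a ketone, the C1/C9 β-hydroxy ketone relationship (retro-aldol, dehydration) with the epimerisable C10–H between them. The real difficulty is an all-carbon quaternary centre (C6) next to the ring-fusion CH in one absolute sense, together with a seven-membered carbocycle carrying a configured allylic oxygen at the ring fusion. The key step exploits the C1–C2=C3(CH3) segment of ring B: at the ketone level it is the enone O=C1–C2=C3(CH3), and removing C2 leaves a 2-methylcyclohexanone enol derivative (C1=C3) inside a cis-hydrindane, which a Diels–Alder reaction of a 3-methylcyclopentenone assembles directly.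

## Logic of the disconnections

**25 ⇒ 24 ⇒ 19 + 22.** The two O–Si bonds of 24 and then the acyl C–O bond of the C1 ester are cut. This is the only carbon–heteroatom bond between two carbon frameworks, and cutting it separates the achiral aryl part (22, one step from 20) from the bicyclic alcohol 19, which already holds all four stereocentres. The forward step must acylate a hindered secondary allylic alcohol without ionising the C1–O bond, and the final fluoride treatment must spare the ester.

**19 ⇒ 18 ⇒ 17.** The C1–H bond is cut (hydride addition to the ketone 18), then a C2–Br bond is added retrosynthetically to reach 17. C1 is the one stereocentre that a rigid cis-fused bicycle can set by face-selective hydride addition, and 17 is the direct product of a carbene ring enlargement. The forward demand is hydride entry on the β face; the C9 oxygen therefore stays silylated through the reduction, so that the α face is screened and no hydroxyl-directed delivery can compete. Debromination must not reduce the enone.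

**17 ⇒ 14 + 15.** C1–C2 and C2–C3 are cut, so C2 leaves as a one-carbon unit from 15. The seven-membered ring becomes a six-membered one and the problem reduces to a cis-hydrindane. The forward step needs the enol ether double bond of 14 exactly between C1 and C3 and must leave C6, C9 and C10 untouched.

**14 ⇒ 12 ⇒ 11 ⇒ 10 ⇒ 9.** No skeletal bond is cut here. The C1=C3 enol ether is traced to conjugate reduction of the C3=C4 enone 12, the only way to fix the enolate regiochemistry away from C10. 12 is the silyl ether of 11, 11 the oxidation product of allylic alcohol 10, and 10 the desilylated form of 9. The C1 oxygen has to stay masked until C9 is no longer a ketone (otherwise a 1,3-diketone or a retro-aldol-prone β-hydroxy ketone results), and the C9 hydroxyl has to be masked before any basic step once C1 is a ketone.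

**9 ⇒ 8.** The C9–isopropyl bond is cut. This reveals a cyclopentanone whose α-carbon is the ring fusion. The forward step needs a weakly basic isopropyl nucleophile entering on the convex β face, anti to C1.

**8 ⇒ 6 ⇒ 3 + 5.** A carboxylate is first reattached at C10 (6), then C5–C6 and C1–C10 are cut in a Diels–Alder sense. This gives two simple achiral partners, and one catalyst-controlled event fixes C6 absolutely; the cis fusion at C10 is restored when the ester is removed. The dienophile must be doubly activated to react at its fully substituted β-carbon, and the activating ester must come off under mild conditions because the C1 oxygen is β to the C9 ketone in 8. For that reason 3 is an allyl ester.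

**3 ⇒ 2 ⇒ 1; 5 ⇒ 4; 22 ⇒ 20.** The ester carbon of 3 is cut (carbonylation of the C–I bond of 2, itself from 1), the O–Si bond of 5 (from 4) and the O–Si bond of 22 (from 20). All are one-step functionalisations of commercial materials.

## Other disconnections considered

**Alternative 1:** The cut is C6–C10 and C4–C5 in an alkene isomer of the skeleton. Forward, [Rh(CO)2Cl]2 would open the cyclopropane of the acyclic tertiary allylic alcohol A1 at its less substituted bond and join the vinylcyclopropane (vinyl C10=C1, ring carbons C2, C3, C4) to the tethered 1,1-disubstituted alkene C5=C6 in a (5+2) cycloaddition, giving the bicyclic alcohol A2 with both rings closed at once.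
- In favour: one catalytic step makes both rings, the quaternary C6 and the cis fusion from a linear precursor. In ring-forming economy this is better than the chosen plan, which needs two ring events (steps 4 and 11) and carries an ester and a bromine that are later removed.
- Against: the facial sense at C6/C10 must be relayed from C9, a fully substituted carbinol whose hydroxyl and isopropyl groups differ little in the tether, so diastereocontrol is uncertain. 1,1-Disubstituted alkenes are the slow 2π partners. A1 itself needs an enantioselective construction of a tertiary allylic alcohol carrying a trans-cyclopropane. A2 also has the alkene at C1=C2 and an sp3 C3, so an allylic transposition with α-oxygen delivery to C1 is still required (for example an ene reaction with singlet oxygen, which must take H-3 and not H-10).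
- Comparison: on mechanism the metallacycle pathway gives the cis fusion as reliably as the Diels–Alder step, so the two are equal there. On structure the chosen plan sets C6 by a catalyst and C9 and C1 by convex-face additions to a rigid bicycle, which is easier to predict. On step count the alternative is probably shorter to the bicycle but not clearly shorter to the target.

**Alternative 2:** The cut is C6–C7 and C9–C10; ring A is annulated onto an intact ring B. Forward, 1-isopropylcyclopropanol A4 is opened by Et2Zn to a zinc homoenolate (C7–C8–C9=O), which adds under copper catalysis to C6 of the symmetric 3,6-dimethylcyclohepta-2,6-dienone A3. The zinc enolate at C10 then closes onto the isopropyl ketone to give the β-hydroxy enone A5.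
- In favour: A5 is the desilylated form of 18, reached in a single bond-forming operation from an achiral dienone with no protecting groups and the C2=C3 enone already in place. In step economy this is clearly better than the chosen plan.
- Against: the desymmetrising conjugate addition has to create a quaternary centre enantioselectively with a weakly nucleophilic homoenolate at a β,β-disubstituted position. The silyl chloride activation usually needed for such additions would trap the enolate and stop the aldol. The aldol must also deliver 9R, and A5 forms under the very conditions that favour its retro-aldol cleavage. A3 has to be prepared as well.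
- Comparison: the five-ring aldol closure should give the cis fusion, equal to the chosen plan. Absolute control rests on a single untested enantioselective event, whereas the chosen plan uses more steps but each stereocentre comes from a reaction class with a working model.

**Alternative 3:** The cut is the aldol bond C10–C1 of ring B. Forward, SmI2 reduces the C–Br bond of the bromo keto enal A6 to a samarium enolate located regiospecifically at C10, which adds to the tethered (Z)-enal and closes the seven-membered ring to the β-hydroxy ketone A7.
- In favour: the absolute configuration at C6 would come from a chiral-pool terpene alcohol and not from asymmetric catalysis; on this point the alternative is at least the equal of the chosen plan and arguably better. The C1 hydroxyl and the C2=C3 alkene arrive in place, so no oxidation-level changes or bromine removal are needed, and the enolate forms without base.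
- Against: turning a tertiary CH(CH3) stereocentre into the quaternary C6 needs a stereoretentive C–C bond formation at that carbon and a long sequence to A6. The (Z)-enal can isomerise to the (E)-isomer, which cannot cyclise. A seven-membered aldol closure is entropically poor and reversible, and SmI2 can also reduce the enal. C1 and C10 are set together by a chelated medium-ring transition state, which is harder to predict than the hydride addition of step 13. The isopropyl group would then have to be added to a β-hydroxy ketone, whereas the chosen plan introduces it before any such unit exists.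
- Comparison: the step count is comparable. Mechanistically a direct medium-ring closure is set against a ring enlargement of an easily made six-membered ring, and the latter is the safer ring-forming event.

Key step: step 11

Remarks and assumptions (chemistry):
- The hydrindene/hydroazulene names are shorthand for the bicyclo[4.3.0]nonene and bicyclo[5.3.0]decene skeletons with the C1–C10 locants defined above (C2 is absent in the hydrindanes); β is the face of H-10.
- The enantiomer of the tert-butyl-bis(oxazoline) complex of divalent copper is chosen to expose the enone face of 3 that leads to (6S,10R)-6.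
- Assumption: 6–10 are drawn as the ketone-endo adduct (C1 siloxy group α, trans to the C10 ester); the C1 epimer would converge at 11.

## Route

Step 1
Reactants: 1 3-methylcyclopent-2-en-1-one
Product: 2 2-iodo-3-methylcyclopent-2-en-1-one
Conditions: I2, pyridine, CH2Cl2, 0 → 25 °C
Reagents that add atoms: iodine, II
Why: α-Iodination of a conjugated enone by the amine addition–iodination–elimination sequence; the vinyl iodide is the handle for carbonylation.

Step 2
Reactants: 2 2-iodo-3-methylcyclopent-2-en-1-one
Product: 3 allyl 2-methyl-5-oxocyclopent-1-ene-1-carboxylate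
Conditions: CO (1 atm), allyl alcohol, Pd(OAc)2, PPh3, i-Pr2NEt, DMF, 50 °C
Reagents that add atoms: carbon monoxide, [C-]#[O+]; allyl alcohol, C=CCO
Why: Palladium-catalysed alkoxycarbonylation (oxidative addition of the C–I bond to zerovalent palladium, CO insertion, alcoholysis of the acyl complex); the allyl ester is chosen so that the activating group can later be removed at room temperature.

Step 3
Reactants: 4 (E)-2-methylbut-2-enal
Product: 5 (1E)-1-(tert-butyldimethylsilyloxy)-2-methylbuta-1,3-diene
Conditions: TBSOTf, Et3N, Et2O, 0 → 25 °C
Reagents that add atoms: tert-butyldimethylsilyl triflate, CC(C)(C)[Si](C)(C)OS(=O)(=O)C(F)(F)F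
Why: O-Silylation of the enal and γ-deprotonation (silyl dienol ether formation) should give mainly the (1E)-diene, the isomer that reaches the s-cis form needed for cycloaddition.

Step 4
Reactants: 3 allyl 2-methyl-5-oxocyclopent-1-ene-1-carboxylate; 5 (1E)-1-(tert-butyldimethylsilyloxy)-2-methylbuta-1,3-diene
Product: 6 allyl (1R,6S,10R)-1-(tert-butyldimethylsilyloxy)-3,6-dimethyl-9-oxo-cis-hydrind-3-ene-10-carboxylate
Conditions: Cu(OTf)2 (10 mol %), t-Bu-box (11 mol %, the enantiomer that gives the 6S,10R adduct), 4 Å MS, CH2Cl2, −20 → 25 °C
Reagents that add atoms: none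
Why: Catalytic enantioselective Diels–Alder reaction: the 1,3-dicarbonyl unit of 3 chelates the bis(oxazoline)-bound divalent copper, which activates the enone and screens one face; the CH2 terminus of the diene (largest HOMO coefficient, future C5) bonds to the β-carbon C6 and the siloxy carbon C1 to C10. Suprafacial addition makes the ester and the C6 methyl cis, the ligand sets C6 and C10 absolutely, and the ketone-endo approach places the C1 siloxy group trans to the ester.

Step 5
Reactants: 6 allyl (1R,6S,10R)-1-(tert-butyldimethylsilyloxy)-3,6-dimethyl-9-oxo-cis-hydrind-3-ene-10-carboxylate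
Product: 8 (1S,6S,10S)-1-(tert-butyldimethylsilyloxy)-3,6-dimethyl-cis-hydrind-3-en-9-one, via β-keto acid 7 (not isolated)
Conditions: Pd(OAc)2 (5 mol %), PPh3, HCO2H, Et3N, THF, 25 → 40 °C
Reagents that add atoms: none
Why: Tsuji–Trost-type deallylation: zerovalent palladium ionises the allyl ester, formate reduces the allyl unit to propene, and the β-keto acid 7 loses CO2 through its cyclic transition state; protonation at C10 with equilibration through the enol in the amine buffer should give the cis-fused ketone (H-10 cis to the C6 methyl), the more stable fusion here. A hot halide dealkoxycarbonylation of a methyl ester would generate the C10 enolate next to the C1 siloxy leaving group, which is why the allyl ester is carried.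

Step 6
Reactants: 8 (1S,6S,10S)-1-(tert-butyldimethylsilyloxy)-3,6-dimethyl-cis-hydrind-3-en-9-one
Product: 9 (1S,6S,9R,10S)-1-(tert-butyldimethylsilyloxy)-9-isopropyl-3,6-dimethyl-cis-hydrind-3-en-9-ol
Conditions: i-PrMgCl, CeCl3, THF, −78 → 0 °C
Reagents that add atoms: isopropylmagnesium chloride, CC(C)[Mg]Cl
Why: 1,2-Addition of an organocerium reagent, whose low basicity suppresses enolisation toward C10 (and with it β-elimination of the C1 siloxy group) and β-hydride reduction; attack on the convex β face, anti to C1, puts the isopropyl group cis to H-10 and the hydroxyl α, setting C9 as 9R.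

Step 7
Reactants: 9 (1S,6S,9R,10S)-1-(tert-butyldimethylsilyloxy)-9-isopropyl-3,6-dimethyl-cis-hydrind-3-en-9-ol
Product: 10 (1S,6S,9R,10S)-9-isopropyl-3,6-dimethyl-cis-hydrind-3-ene-1,9-diol
Conditions: TBAF, THF, 25 °C
Reagents that add atoms: none
Why: Fluoride cleavage of the secondary allylic silyl ether; with no carbonyl group present the alkoxides cannot fragment.

Step 8
Reactants: 10 (1S,6S,9R,10S)-9-isopropyl-3,6-dimethyl-cis-hydrind-3-ene-1,9-diol
Product: 11 (6S,9R,10R)-9-hydroxy-9-isopropyl-3,6-dimethyl-cis-hydrind-3-en-1-one
Conditions: Dess–Martin periodinane, NaHCO3, CH2Cl2, 0 → 25 °C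
Reagents that add atoms: none
Why: Hypervalent-iodine oxidation of the secondary allylic alcohol to the conjugated enone; the tertiary carbinol is inert and the buffer protects the β-hydroxy ketone from acid-induced dehydration. C10 is now α to a ketone, but the cis fusion is expected to remain the stable one.

Step 9
Reactants: 11 (6S,9R,10R)-9-hydroxy-9-isopropyl-3,6-dimethyl-cis-hydrind-3-en-1-one
Product: 12 (6S,9R,10R)-9-isopropyl-3,6-dimethyl-9-(trimethylsilyloxy)-cis-hydrind-3-en-1-one
Conditions: N-(trimethylsilyl)imidazole, CH2Cl2, 25 → 40 °C
Reagents that add atoms: N-(trimethylsilyl)imidazole, C[Si](C)(C)n1ccnc1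
Why: Neutral silyl transfer to the hindered tertiary alcohol without enolising the ketone; the ether prevents alkoxide-triggered retro-aldol cleavage in steps 10 and 11 and later screens the α face in step 13.

Step 10
Reactants: 12 (6S,9R,10R)-9-isopropyl-3,6-dimethyl-9-(trimethylsilyloxy)-cis-hydrind-3-en-1-one
Product: 14 (6R,9R,10R)-9-isopropyl-3,6-dimethyl-1,9-bis(trimethylsilyloxy)-cis-hydrind-1(3)-ene, via lithium enolate 13 (not isolated)
Conditions: LiBH(s-Bu)3, THF, −78 °C; then Me3SiCl, Et3N, −78 → 0 °C
Reagents that add atoms: chlorotrimethylsilane, C[Si](C)(C)Cl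
Why: Conjugate hydride addition of a hindered trialkylborohydride to the α-methyl enone (its β-carbon C4 carries one substituent only) gives the enolate 13 regiospecifically between C1 and C3, and O-silylation traps it as the tetrasubstituted enol ether; deprotonation of the saturated ketone could not exclude enolisation toward C10.

Step 11
Reactants: 14 (6R,9R,10R)-9-isopropyl-3,6-dimethyl-1,9-bis(trimethylsilyloxy)-cis-hydrind-1(3)-ene; 15 bromoform
Product: 17 (6R,9R,10R)-2-bromo-9-isopropyl-3,6-dimethyl-9-(trimethylsilyloxy)-cis-hydroazul-2-en-1-one, via dibromocyclopropane 16 (not isolated)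
Conditions: CHBr3, KOt-Bu, pentane, −30 → 0 °C; filter; then propylene oxide, PhMe, 50 °C
Reagents that add atoms: none
Why: KOt-Bu deprotonates 15 and α-elimination of bromide gives singlet dibromocarbene, an electrophile that adds in a concerted cheletropic (2+1) fashion to the only electron-rich π bond of 14, the C1=C3 enol ether, forming C1–C2 and C2–C3 in cyclopropane 16. On warming, the bromide on C2 that is syn to the six-membered ring ionises while the shared C1–C3 bond breaks in a disrotatory two-electron electrocyclic opening (cyclopropyl to allyl, Woodward–Hoffmann–DePuy rule), the ring bonds turning inward as a cis allyl unit inside a ring requires, with the C1 siloxy oxygen stabilising the cation. Bromide then removes the trimethylsilyl group (the bromosilane is scavenged by propylene oxide), leaving the 2-bromo enone 17 with C2 inserted between C1 and C3. The closest known reaction type is dihalocarbene addition to trimethylsilyl enol ethers of cyclic ketones with ring enlargement to 2-halocycloalk-2-enones. The seven-membered ring is closed by ring expansion (cyclopropanation across a ring bond, then cleavage of that bond) and not by end-to-end cyclisation, so no medium-ring entropy penalty is paid. No stereocentre is created: the transient C1 and C3 centres of 16 vanish and C6, C9 and C10 are spectators. The selectivity needed is regiochemical, C2 entering on the C3 side of C1 and not between C1 and C10, and it is secured because step 10 fixed the enol ether toward C3; 14 has no other alkene. Filtering off the alkoxide before the opening and scavenging the bromosilane under neutral conditions protect C10 (now α to the C1 ketone) and the tertiary silyl ether.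

Step 12
Reactants: 17 (6R,9R,10R)-2-bromo-9-isopropyl-3,6-dimethyl-9-(trimethylsilyloxy)-cis-hydroazul-2-en-1-one
Product: 18 (6R,9R,10R)-9-isopropyl-3,6-dimethyl-9-(trimethylsilyloxy)-cis-hydroazul-2-en-1-one
Conditions: Bu3SnH (1.05 equiv, slow addition), Pd(PPh3)4 (5 mol %), THF, 25 °C
Reagents that add atoms: none
Why: Palladium-catalysed hydrodebromination (oxidative addition of the activated C2–Br bond to zerovalent palladium, hydride transfer from tin, reductive elimination); one equivalent of hydride added slowly should keep conjugate reduction of the β,β-disubstituted enone negligible.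

Step 13
Reactants: 18 (6R,9R,10R)-9-isopropyl-3,6-dimethyl-9-(trimethylsilyloxy)-cis-hydroazul-2-en-1-one
Product: 19 (1R,6R,9R,10S)-9-isopropyl-3,6-dimethyl-9-(trimethylsilyloxy)-cis-hydroazul-2-en-1-ol
Conditions: NaBH4, CeCl3·7H2O, MeOH–THF, −78 °C
Reagents that add atoms: none
Why: Luche 1,2-reduction; hydride should enter from the convex β face (that of H-10), because the α face is screened by ring A and by the C9 siloxy group, which is kept on for this purpose and also rules out hydroxyl-directed delivery. The new C1 hydroxyl is then α and H-1 cis to H-10 (1R).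

Step 14
Reactants: 20 3-hydroxy-4-methoxybenzoic acid
Product: 22 3-(tert-butyldimethylsilyloxy)-4-methoxybenzoic acid, via bis-silyl derivative 21 (not isolated)
Conditions: TBSCl (2.5 equiv), imidazole, DMF, 25 °C; then AcOH–THF–H2O, 25 °C
Reagents that add atoms: tert-butyldimethylsilyl chloride, CC(C)(C)[Si](C)(C)Cl
Why: Silylation of both acidic groups; the silyl ester is far more labile than the aryl silyl ether, so mild aqueous acid returns the carboxylic acid only.

Step 15
Reactants: 19 (1R,6R,9R,10S)-9-isopropyl-3,6-dimethyl-9-(trimethylsilyloxy)-cis-hydroazul-2-en-1-ol; 22 3-(tert-butyldimethylsilyloxy)-4-methoxybenzoic acid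
Product: 24 (1R,6R,9R,10S)-9-isopropyl-3,6-dimethyl-9-(trimethylsilyloxy)-cis-hydroazul-2-en-1-yl 3-(tert-butyldimethylsilyloxy)-4-methoxybenzoate, via acid chloride 23 (not isolated)
Conditions: 22, 1-chloro-N,N,2-trimethylprop-1-en-1-amine, CH2Cl2, 0 → 25 °C; then 19, Et3N, DMAP, CH2Cl2, 25 → 40 °C
Reagents that add atoms: none
Why: The acid is converted into its chloride under neutral conditions by an α-chloro enamine (no HCl to attack the aryl silyl ether), followed by DMAP-catalysed acylation of the only free hydroxyl of 19; base-buffered, non-ionising conditions keep the allylic C1–O bond and its configuration intact.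

Step 16
Reactants: 24 (1R,6R,9R,10S)-9-isopropyl-3,6-dimethyl-9-(trimethylsilyloxy)-cis-hydroazul-2-en-1-yl 3-(tert-butyldimethylsilyloxy)-4-methoxybenzoate
Product: 25 (1R,6R,9R,10S)-9-hydroxy-9-isopropyl-3,6-dimethyl-cis-hydroazul-2-en-1-yl 3-hydroxy-4-methoxybenzoate
Conditions: TBAF, AcOH, THF, 0 → 25 °C
Reagents that add atoms: none
Why: Fluoride cleaves the aryl tert-butyldimethylsilyl ether and the tertiary trimethylsilyl ether; acetic acid buffers the phenoxide and alkoxide so that the allylic benzoate is neither hydrolysed nor eliminated.

## Compound list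

1 | 3-methylcyclopent-2-en-1-one | CC1=CC(=O)CC1 | starting material
2 | 2-iodo-3-methylcyclopent-2-en-1-one | CC1=C(I)C(=O)CC1 | intermediate
3 | allyl 2-methyl-5-oxocyclopent-1-ene-1-carboxylate | CC1=C(C(=O)OCC=C)C(=O)CC1 | intermediate
4 | (E)-2-methylbut-2-enal (tiglaldehyde) | C/C=C(\C)C=O | starting material
5 | (1E)-1-(tert-butyldimethylsilyloxy)-2-methylbuta-1,3-diene | C=C/C(C)=C/O[Si](C)(C)C(C)(C)C | intermediate
6 | allyl (1R,6S,10R)-1-(tert-butyldimethylsilyloxy)-3,6-dimethyl-9-oxo-cis-hydrind-3-ene-10-carboxylate (ester and C6 methyl β, siloxy α) | CC(C)(C)[Si](C)(C)O[C@@H]1C(C)=CC[C@]2(C)CCC(=O)[C@]12C(=O)OCC=C | intermediate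
7 | (1R,6S,10R)-1-(tert-butyldimethylsilyloxy)-3,6-dimethyl-9-oxo-cis-hydrind-3-ene-10-carboxylic acid (not isolated) | CC(C)(C)[Si](C)(C)O[C@@H]1C(C)=CC[C@]2(C)CCC(=O)[C@]12C(=O)O | intermediate
8 | (1S,6S,10S)-1-(tert-butyldimethylsilyloxy)-3,6-dimethyl-cis-hydrind-3-en-9-one (H-10 cis to C6 methyl) | CC(C)(C)[Si](C)(C)O[C@@H]1C(C)=CC[C@]2(C)CCC(=O)[C@H]12 | intermediate
9 | (1S,6S,9R,10S)-1-(tert-butyldimethylsilyloxy)-9-isopropyl-3,6-dimethyl-cis-hydrind-3-en-9-ol (isopropyl β, hydroxyl α) | CC(C)(C)[Si](C)(C)O[C@@H]1C(C)=CC[C@]2(C)CC[C@@](O)(C(C)C)[C@H]12 | intermediate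
10 | (1S,6S,9R,10S)-9-isopropyl-3,6-dimethyl-cis-hydrind-3-ene-1,9-diol | O[C@@H]1C(C)=CC[C@]2(C)CC[C@@](O)(C(C)C)[C@H]12 | intermediate
11 | (6S,9R,10R)-9-hydroxy-9-isopropyl-3,6-dimethyl-cis-hydrind-3-en-1-one | O=C1C(C)=CC[C@]2(C)CC[C@@](O)(C(C)C)[C@H]12 | intermediate
12 | (6S,9R,10R)-9-isopropyl-3,6-dimethyl-9-(trimethylsilyloxy)-cis-hydrind-3-en-1-one | O=C1C(C)=CC[C@]2(C)CC[C@@](O[Si](C)(C)C)(C(C)C)[C@H]12 | intermediate
13 | lithium enolate of 12, enolate double bond C1=C3 (not isolated) | [Li+].[O-]C1=C(C)CC[C@]2(C)CC[C@@](O[Si](C)(C)C)(C(C)C)[C@H]12 | intermediate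
14 | (6R,9R,10R)-9-isopropyl-3,6-dimethyl-1,9-bis(trimethylsilyloxy)-cis-hydrind-1(3)-ene (enol ether C1=C3) | C[Si](C)(C)OC1=C(C)CC[C@]2(C)CC[C@@](O[Si](C)(C)C)(C(C)C)[C@H]12 | intermediate
15 | bromoform | BrC(Br)Br | starting material
16 | dibromocyclopropane from 14: CBr2 (C2) bridging C1 and C3 on the β face, siloxy on C1 and methyl on C3 α (not isolated) | C[Si](C)(C)O[C@]1(C2(Br)Br)[C@]2(C)CC[C@]3(C)CC[C@@](O[Si](C)(C)C)(C(C)C)[C@H]13 | intermediate
17 | (6R,9R,10R)-2-bromo-9-isopropyl-3,6-dimethyl-9-(trimethylsilyloxy)-cis-hydroazul-2-en-1-one | O=C1C(Br)=C(C)CC[C@]2(C)CC[C@@](O[Si](C)(C)C)(C(C)C)[C@H]12 | intermediate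
18 | (6R,9R,10R)-9-isopropyl-3,6-dimethyl-9-(trimethylsilyloxy)-cis-hydroazul-2-en-1-one | O=C1C=C(C)CC[C@]2(C)CC[C@@](O[Si](C)(C)C)(C(C)C)[C@H]12 | intermediate
19 | (1R,6R,9R,10S)-9-isopropyl-3,6-dimethyl-9-(trimethylsilyloxy)-cis-hydroazul-2-en-1-ol (C1 hydroxyl α, H-1 cis to H-10) | O[C@@H]1C=C(C)CC[C@]2(C)CC[C@@](O[Si](C)(C)C)(C(C)C)[C@H]12 | intermediate
20 | 3-hydroxy-4-methoxybenzoic acid (isovanillic acid) | COc1ccc(C(=O)O)cc1O | starting material
21 | tert-butyldimethylsilyl 3-(tert-butyldimethylsilyloxy)-4-methoxybenzoate (not isolated) | COc1ccc(C(=O)O[Si](C)(C)C(C)(C)C)cc1O[Si](C)(C)C(C)(C)C | intermediate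
22 | 3-(tert-butyldimethylsilyloxy)-4-methoxybenzoic acid | COc1ccc(C(=O)O)cc1O[Si](C)(C)C(C)(C)C | intermediate
23 | 3-(tert-butyldimethylsilyloxy)-4-methoxybenzoyl chloride (not isolated) | COc1ccc(C(=O)Cl)cc1O[Si](C)(C)C(C)(C)C | intermediate
24 | (1R,6R,9R,10S)-9-isopropyl-3,6-dimethyl-9-(trimethylsilyloxy)-cis-hydroazul-2-en-1-yl 3-(tert-butyldimethylsilyloxy)-4-methoxybenzoate | COc1ccc(C(=O)O[C@@H]2C=C(C)CC[C@]3(C)CC[C@@](O[Si](C)(C)C)(C(C)C)[C@H]23)cc1O[Si](C)(C)C(C)(C)C | intermediate
25 | (1R,6R,9R,10S)-9-hydroxy-9-isopropyl-3,6-dimethyl-cis-hydroazul-2-en-1-yl 3-hydroxy-4-methoxybenzoate, i.e. (3R,3aS,4R,8aR)-3-hydroxy-6,8a-dimethyl-3-(propan-2-yl)-1,2,3,3a,4,7,8,8a-octahydroazulen-4-yl 3-hydroxy-4-methoxybenzoate | COc1ccc(C(=O)O[C@@H]2C=C(C)CC[C@]3(C)CC[C@@](O)(C(C)C)[C@H]23)cc1O | target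

## Step count and least certain steps

Total: 16 steps. Longest linear sequence: 14 steps (1 → 25 through steps 1, 2, 4–13, 15 and 16); steps 3 and 14 prepare the diene and the aroyl partner.

**Step 11 (key step).** Carbene uptake may be slow at a tetrasubstituted enol ether flanked by C10 and the fully substituted C9, so that hydrolysis of the enol ether to the saturated ketone competes. The cyclopropane may also open before the alkoxide is removed, exposing the bromo enone to base (epimerisation at C10, γ-deprotonation and deconjugation), and liberated bromosilane may strip the tertiary silyl ether. Fallback: from 14, Simmons–Smith cyclopropanation (Et2Zn, CH2I2, CH2Cl2, 0 °C) gives the siloxycyclopropane F1. One-electron oxidation with FeCl3 in DMF cleaves the shared C1–C3 bond to the ring-enlarged β-keto radical, which takes up chlorine to give the 3-chloro ketone F2. NaOAc in MeOH eliminates HCl into conjugation and the route is rejoined at 18; step 12 is then not needed.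

**Step 4.** The tetrasubstituted, β,β-disubstituted dienophile may be too unreactive toward the chelating copper catalyst, since two adjacent quaternary carbons are formed. A stepwise Mukaiyama–Michael pathway or silyl transfer from the diene may also erode enantioselectivity or consume the diene. Fallback: from 3 and 5, the cycloaddition is run with an achiral Lewis acid (Et2AlCl, CH2Cl2, −78 → 0 °C), which gives 6 together with its mirror image, the ent-adduct F3.
- Steps 5–7 applied to this racemate pass through the ent-β-keto acid F4, the ent-ketone F5 and the ent-carbinol F6 to 10 mixed with the ent-diol F7.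
- Esterification of the secondary C1 hydroxyl with (S)-O-acetylmandelic acid (DCC, DMAP, CH2Cl2) gives two diastereomers, the acetylmandelate of 10 F8 and the acetylmandelate of the ent-diol F9, which are separated by chromatography or crystallisation.
- Methanolysis of F8 (K2CO3, MeOH) returns enantiopure 10, where the route is rejoined.

**Step 13.** Facial selectivity may be poor: the β face carries the C6 methyl in a 1,3-relationship to C1, and the balance between it and the α-face screening by ring A depends on the ring B conformation. Fallback: from 18, if hydride enters on the α face the product is the C1-epimeric alcohol F10. Its Mitsunobu esterification with 22 (PPh3, diisopropyl azodicarboxylate, PhMe, 0 → 25 °C) inverts C1 and forms the ester in the same operation, rejoining the route at 24 (step 15 is then not needed).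

**Step 6.** The secondary organometallic may enolise the ketone toward C10 (with β-elimination of the C1 siloxy group) or reduce it by β-hydride transfer instead of adding. Fallback: from 8, isopropenylmagnesium bromide–CeCl3 (an sp2 nucleophile that is smaller and cannot transfer a β-hydride in the same way) gives the isopropenyl carbinol F11. Its 1,1-disubstituted alkene is hydrogenated selectively over the trisubstituted ring alkene with RhCl(PPh3)3 and H2 (benzene, 25 °C), rejoining the route at 9.

**Step 2.** The allyl ester product may be ionised by zerovalent palladium (allyl scrambling, allyl ether formation), and allyl alcohol may be consumed by Heck-type insertion, lowering conversion. Fallback: from 2, methoxycarbonylation (CO, MeOH, same catalyst) gives the methyl ester F12, the cycloaddition of step 4 then gives the methyl ester adduct F13, and halide-induced dealkoxycarbonylation (LiCl, wet DMSO, 130 °C, Krapcho) rejoins the route at 8. The cost is heating the β-siloxy ketone, which step 5 was designed to avoid.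

## Further compounds

F1 | step 11 | siloxycyclopropane from 14 (CH2 bridging C1 and C3 on the β face; other centres as in 14) | C[Si](C)(C)O[C@]1(C2)[C@]2(C)CC[C@]3(C)CC[C@@](O[Si](C)(C)C)(C(C)C)[C@H]13
F2 | step 11 | (6S,9R,10R)-3-chloro-9-isopropyl-3,6-dimethyl-9-(trimethylsilyloxy)-cis-hydroazulan-1-one (C3 epimers) | O=C1CC(C)(Cl)CC[C@]2(C)CC[C@@](O[Si](C)(C)C)(C(C)C)[C@H]12
F3 | step 4 | ent-adduct: allyl (1S,6R,10S)-1-(tert-butyldimethylsilyloxy)-3,6-dimethyl-9-oxo-cis-hydrind-3-ene-10-carboxylate | CC(C)(C)[Si](C)(C)O[C@H]1C(C)=CC[C@@]2(C)CCC(=O)[C@@]12C(=O)OCC=C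
F4 | step 4 | ent-β-keto acid: (1S,6R,10S)-1-(tert-butyldimethylsilyloxy)-3,6-dimethyl-9-oxo-cis-hydrind-3-ene-10-carboxylic acid | CC(C)(C)[Si](C)(C)O[C@H]1C(C)=CC[C@@]2(C)CCC(=O)[C@@]12C(=O)O
F5 | step 4 | ent-ketone: (1R,6R,10R)-1-(tert-butyldimethylsilyloxy)-3,6-dimethyl-cis-hydrind-3-en-9-one | CC(C)(C)[Si](C)(C)O[C@H]1C(C)=CC[C@@]2(C)CCC(=O)[C@@H]12
F6 | step 4 | ent-carbinol: (1R,6R,9S,10R)-1-(tert-butyldimethylsilyloxy)-9-isopropyl-3,6-dimethyl-cis-hydrind-3-en-9-ol | CC(C)(C)[Si](C)(C)O[C@H]1C(C)=CC[C@@]2(C)CC[C@](O)(C(C)C)[C@@H]12
F7 | step 4 | ent-diol: (1R,6R,9S,10R)-9-isopropyl-3,6-dimethyl-cis-hydrind-3-ene-1,9-diol | O[C@H]1C(C)=CC[C@@]2(C)CC[C@](O)(C(C)C)[C@@H]12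
F8 | step 4 | C1 (S)-O-acetylmandelate of 10 | CC(=O)O[C@H](C(=O)O[C@@H]1C(C)=CC[C@]2(C)CC[C@@](O)(C(C)C)[C@H]12)c1ccccc1
F9 | step 4 | C1 (S)-O-acetylmandelate of the ent-diol | CC(=O)O[C@H](C(=O)O[C@H]1C(C)=CC[C@@]2(C)CC[C@](O)(C(C)C)[C@@H]12)c1ccccc1
F10 | step 13 | C1-epimeric alcohol: (1S,6R,9R,10S)-9-isopropyl-3,6-dimethyl-9-(trimethylsilyloxy)-cis-hydroazul-2-en-1-ol | O[C@H]1C=C(C)CC[C@]2(C)CC[C@@](O[Si](C)(C)C)(C(C)C)[C@H]12
F11 | step 6 | isopropenyl carbinol: 1-(tert-butyldimethylsilyloxy)-3,6-dimethyl-9-(prop-1-en-2-yl)-cis-hydrind-3-en-9-ol (configuration as in 9) | CC(C)(C)[Si](C)(C)O[C@@H]1C(C)=CC[C@]2(C)CC[C@@](O)(C(C)=C)[C@H]12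
F12 | step 2 | methyl 2-methyl-5-oxocyclopent-1-ene-1-carboxylate | COC(=O)C1=C(C)CCC1=O
F13 | step 2 | methyl (1R,6S,10R)-1-(tert-butyldimethylsilyloxy)-3,6-dimethyl-9-oxo-cis-hydrind-3-ene-10-carboxylate | CC(C)(C)[Si](C)(C)O[C@@H]1C(C)=CC[C@]2(C)CCC(=O)[C@]12C(=O)OC
A1 | alternative 1 | (1E)-6-methyl-1-(trans-2-methylcyclopropyl)-3-(propan-2-yl)hepta-1,6-dien-3-ol (acyclic tertiary allylic alcohol) | C=C(C)CC[C@@](O)(C(C)C)/C=C/[C@H]1C[C@@H]1C
A2 | alternative 1 | cis-fused bicyclic alcohol with the C1=C2 alkene and an sp3 methyl-bearing C3 | C1=C[C@@H](C)CC[C@]2(C)CC[C@@](O)(C(C)C)[C@H]12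
A3 | alternative 2 | 3,6-dimethylcyclohepta-2,6-dien-1-one | O=C1C=C(C)CCC(C)=C1
A4 | alternative 2 | 1-(propan-2-yl)cyclopropan-1-ol | CC(C)C1(O)CC1
A5 | alternative 2 | (6R,9R,10R)-9-hydroxy-9-isopropyl-3,6-dimethyl-cis-hydroazul-2-en-1-one (β-hydroxy enone) | O=C1C=C(C)CC[C@]2(C)CC[C@@](O)(C(C)C)[C@H]12
A6 | alternative 3 | (2Z)-5-(2-bromo-1-methyl-3-oxocyclopentyl)-3-methylpent-2-enal (C10 bromide epimers) | O=C/C=C(/C)CC[C@]1(C)CCC(=O)C1Br
A7 | alternative 3 | cis-fused β-hydroxy ketone with the C9 ketone, the C1 hydroxyl and the C2=C3 alkene | O[C@@H]1C=C(C)CC[C@]2(C)CCC(=O)[C@H]12
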